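**Retrosynthetic overview**

1. Ring numbering used throughout: O1, C2 (4-hydroxy-3,5-dimethoxyphenyl), C3, C4 (OH), C5, C6 (arylethyl). The SMILES encodes the all-cis (2S,4R,6S) isomer, with all three substituents equatorial. TIPS = triisopropylsilyl.
2. Endgame, read backwards: free phenols from the bis-TIPS ether; C4–OH by axial hydride addition to the 2,6-cis pyran-4-one; C2–H by cis hydrogenation of a 2,3-dihydro-4H-pyran-4-one (C2=C3).
3. Key disconnection of that dihydropyranone: C4–C5 and O1–C2, a formal [3+3] union. The dinucleophile is a chiral β-lithio lithium alkoxide, LiC5H2–C6H(OLi)–CH2CH2Ar, made from an (S)-chlorohydrin. The dielectrophile is a 3-arylpropynoyl Weinreb amide (C4 = amide carbon, C2 = aryl-bearing alkyne carbon). The pyran ring is the only ring made, and it forms in this step.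
4. Enabling feature: in ring O1–C2–C3–C4–C5–C6, O1 and the C4 oxygen are 1,3-related across C2–C3, so the ring is a reduced vinylogous ester (O1–C2=C3–C4=O) that an alcohol and an aryl ynone can assemble. O1 and C5 are both attached to C6, so one carbinol stereocenter (C6, bought as (S)-epichlorohydrin) carries both nucleophilic sites and later directs C2 and C4.
5. Fragments: the chlorohydrin from vanillin and (S)-epichlorohydrin (benzylic Grignard); the ynamide from syringaldehyde (Corey–Fuchs, then a carbamoyl chloride).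

Key step: step 8

**Route**

Step 1
Reactants: 1 vanillin (4-hydroxy-3-methoxybenzaldehyde)
Product: 2 3-methoxy-4-(TIPS-oxy)benzaldehyde
Conditions: i-Pr3SiCl (1.2 equiv), imidazole (2.5 equiv), DMF, 23 °C
Reagents that add atoms: triisopropylsilyl chloride, CC(C)[Si](Cl)(C(C)C)C(C)C
Why: Imidazole-promoted O-silylation of the phenol (silyl ether formation) should be clean and installs a group that tolerates Grignard, alkyllithium and arene radical-anion conditions but falls to fluoride at the end; no stereocenter is involved.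

Step 2
Reactants: 2 3-methoxy-4-(TIPS-oxy)benzaldehyde
Product: 3 [3-methoxy-4-(TIPS-oxy)phenyl]methanol
Conditions: NaBH4 (0.5 equiv), MeOH/THF, 0 °C
Reagents that add atoms: none
Why: Borohydride reduction of an aromatic aldehyde to the benzylic alcohol is reliable and leaves the aryl silyl ether untouched at 0 °C.

Step 3
Reactants: 3 [3-methoxy-4-(TIPS-oxy)phenyl]methanol
Product: 4 [4-(chloromethyl)-2-methoxyphenoxy]triisopropylsilane
Conditions: SOCl2 (1.1 equiv), Et3N (1.2 equiv), CH2Cl2, 0 °C; used crude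
Reagents that add atoms: thionyl chloride, O=S(Cl)Cl
Why: Deoxychlorination through the chlorosulfite ester is fast for an electron-rich benzylic alcohol, and the amine scavenges HCl so the silyl ether survives.

Step 4
Reactants: 4 [4-(chloromethyl)-2-methoxyphenoxy]triisopropylsilane; 5 (S)-epichlorohydrin, (2S)-2-(chloromethyl)oxirane
Product: 7 (2S)-1-chloro-4-[3-methoxy-4-(TIPS-oxy)phenyl]butan-2-ol, via benzylic Grignard reagent 6 (not isolated)
Conditions: Mg turnings (3 equiv), Et2O, 0 °C, slow addition of 4 (1.3 equiv); then CuI (10 mol%), 5 (1.0 equiv), THF, −40 → −20 °C; 1 M HCl, 0 °C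
Reagents that add atoms: none
Why: Magnesium insertion gives Grignard reagent 6, and CuI-catalysed SN2 opening of the epoxide at its unsubstituted CH2 (faster than chloride displacement) adds the three-carbon unit; no bond to the stereocenter is made or broken, so the (S) centre of 5 becomes the (S) carbinol of 7, the future C6.

Step 5
Reactants: 8 syringaldehyde (4-hydroxy-3,5-dimethoxybenzaldehyde)
Product: 9 3,5-dimethoxy-4-(TIPS-oxy)benzaldehyde
Conditions: i-Pr3SiCl (1.5 equiv), imidazole (3 equiv), DMAP (0.1 equiv), DMF, 40 °C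
Reagents that add atoms: triisopropylsilyl chloride, CC(C)[Si](Cl)(C(C)C)C(C)C
Why: O-Silylation of the phenol (silyl ether formation), helped by DMAP and gentle warming because the hydroxyl is flanked by two methoxy groups, should give a silyl ether that the same flanking groups shield in later steps.

Step 6
Reactants: 9 3,5-dimethoxy-4-(TIPS-oxy)benzaldehyde
Product: 10 [4-(2,2-dibromovinyl)-2,6-dimethoxyphenoxy]triisopropylsilane
Conditions: CBr4 (2 equiv), PPh3 (4 equiv), CH2Cl2, 0 °C
Reagents that add atoms: carbon tetrabromide, BrC(Br)(Br)Br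
Why: First stage of the Corey–Fuchs reaction, a Wittig-type dibromoolefination that is general for aromatic aldehydes and supplies the carbon that becomes C3.

Step 7
Reactants: 10 [4-(2,2-dibromovinyl)-2,6-dimethoxyphenoxy]triisopropylsilane; 11 N-methoxy-N-methylcarbamoyl chloride
Product: 13 3-[3,5-dimethoxy-4-(TIPS-oxy)phenyl]-N-methoxy-N-methylprop-2-ynamide, via lithium arylacetylide 12 (not isolated)
Conditions: n-BuLi (2.1 equiv), THF, −78 °C; then 11 (1.3 equiv), −78 → 0 °C
Reagents that add atoms: none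
Why: Second stage of the Corey–Fuchs reaction (bromine–lithium exchange and rearrangement to the lithium acetylide) followed by C-acylation of the acetylide with the carbamoyl chloride, a standard entry to alkynyl Weinreb amides; the amide carbon becomes C4.

Step 8
Reactants: 7 (2S)-1-chloro-4-[3-methoxy-4-(TIPS-oxy)phenyl]butan-2-ol; 13 3-[3,5-dimethoxy-4-(TIPS-oxy)phenyl]-N-methoxy-N-methylprop-2-ynamide
Product: 16 (2S)-6-[3,5-dimethoxy-4-(TIPS-oxy)phenyl]-2-{2-[3-methoxy-4-(TIPS-oxy)phenyl]ethyl}-2,3-dihydro-4H-pyran-4-one, via β-lithio lithium alkoxide 14 (not isolated), via β-hydroxy ynone 15 (not isolated)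
Conditions: 7 (1.3 equiv), n-BuLi (1.3 equiv), THF, −78 °C; LiC10H8 (2.6 equiv), −78 °C; 13 (1.0 equiv), −78 °C; CF3CO2H (4 equiv), −78 → 23 °C; p-TsOH·H2O (0.2 equiv), 40 °C, same flask
Reagents that add atoms: none
Why: n-BuLi removes the hydroxyl proton of 7 and LiC10H8 exchanges C–Cl for C–Li to give 14, which persists at −78 °C because loss of Li2O is slow; its primary carbanion (C5) adds once to the amide carbonyl (C4) of 13, CF3CO2H then releases hydroxy ynone 15, and the C6 hydroxyl (O1) adds under acid catalysis to the aryl-bearing alkyne carbon (C2). The closest known reaction types are the trapping of β-oxido organolithium reagents (from chlorohydrins by deprotonation and reductive lithiation) with carbonyl electrophiles, the Weinreb ketone synthesis of ynones, and the acid- or metal-promoted cyclization of β-hydroxy ynones to 2,3-dihydro-4H-pyran-4-ones. The pyran ring closes in the 6-endo-dig mode as an intramolecular oxa-Michael addition. No new stereocenter is formed, and C6 keeps the (S) configuration of 7 because none of its four bonds is broken. The step needs carbonyl addition over conjugate addition, which the hard alkyllithium and the N-methoxy-N-methyl amide secure, and 6-endo over 5-exo closure, which the ynone polarization, reinforced by the electron-rich aryl ring on C2, secures. Acidification before warming keeps the released MeNHOMe protonated so that it cannot add to the ynone.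

Step 9
Reactants: 16 (2S)-6-[3,5-dimethoxy-4-(TIPS-oxy)phenyl]-2-{2-[3-methoxy-4-(TIPS-oxy)phenyl]ethyl}-2,3-dihydro-4H-pyran-4-one
Product: 17 (2S,6S)-2-[3,5-dimethoxy-4-(TIPS-oxy)phenyl]-6-{2-[3-methoxy-4-(TIPS-oxy)phenyl]ethyl}tetrahydro-4H-pyran-4-one (2,6-cis)
Conditions: H2 (1 atm), 10% Pd/C, EtOAc, 23 °C
Reagents that add atoms: none
Why: Heterogeneous catalytic hydrogenation of the vinylogous-ester C2=C3 bond should deliver hydrogen to the ring face opposite the pseudo-equatorial C6 side chain, as is general for 2-substituted 2,3-dihydro-4H-pyran-4-ones, so the new C2–H is cis to C6–H and the aryl group ends up cis to the side chain (2S); ketone and silyl ethers are left intact.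

Step 10
Reactants: 17 (2S,6S)-2-[3,5-dimethoxy-4-(TIPS-oxy)phenyl]-6-{2-[3-methoxy-4-(TIPS-oxy)phenyl]ethyl}tetrahydro-4H-pyran-4-one
Product: 18 (2S,4R,6S)-2-[3,5-dimethoxy-4-(TIPS-oxy)phenyl]-6-{2-[3-methoxy-4-(TIPS-oxy)phenyl]ethyl}tetrahydro-2H-pyran-4-ol (all-cis)
Conditions: NaBH4 (1.5 equiv), MeOH, −40 °C
Reagents that add atoms: none
Why: Borohydride reduction of a chair tetrahydropyran-4-one whose C2 and C6 substituents are both equatorial: the small hydride should attack along the axial trajectory, as with unhindered cyclohexanones, and give the equatorial alcohol, which is the all-cis (4R) isomer.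

Step 11
Reactants: 18 (2S,4R,6S)-2-[3,5-dimethoxy-4-(TIPS-oxy)phenyl]-6-{2-[3-methoxy-4-(TIPS-oxy)phenyl]ethyl}tetrahydro-2H-pyran-4-ol
Product: 19 (2S,4R,6S)-2-(4-hydroxy-3,5-dimethoxyphenyl)-6-[2-(4-hydroxy-3-methoxyphenyl)ethyl]tetrahydro-2H-pyran-4-ol (target)
Conditions: Bu4NF (2.4 equiv), AcOH (2.4 equiv), THF, 0 → 23 °C
Reagents that add atoms: none
Why: Fluoride-induced cleavage of both aryl silyl ethers (desilylation driven by the Si–F bond) frees the two phenols, and the AcOH buffer prevents phenoxide-triggered opening of the benzylic C2–O1 bond; no stereocenter is touched.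

**Compound list**

1 | vanillin (4-hydroxy-3-methoxybenzaldehyde) | COc1cc(C=O)ccc1O | starting material
2 | 3-methoxy-4-(TIPS-oxy)benzaldehyde | COc1cc(C=O)ccc1O[Si](C(C)C)(C(C)C)C(C)C | intermediate
3 | [3-methoxy-4-(TIPS-oxy)phenyl]methanol | COc1cc(CO)ccc1O[Si](C(C)C)(C(C)C)C(C)C | intermediate
4 | [4-(chloromethyl)-2-methoxyphenoxy]triisopropylsilane | COc1cc(CCl)ccc1O[Si](C(C)C)(C(C)C)C(C)C | intermediate
5 | (S)-epichlorohydrin, (2S)-2-(chloromethyl)oxirane | ClC[C@@H]1CO1 | starting material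
6 | [3-methoxy-4-(TIPS-oxy)benzyl]magnesium chloride | COc1cc(C[Mg]Cl)ccc1O[Si](C(C)C)(C(C)C)C(C)C | intermediate (not isolated)
7 | (2S)-1-chloro-4-[3-methoxy-4-(TIPS-oxy)phenyl]butan-2-ol | COc1cc(CC[C@H](O)CCl)ccc1O[Si](C(C)C)(C(C)C)C(C)C | intermediate
8 | syringaldehyde (4-hydroxy-3,5-dimethoxybenzaldehyde) | COc1cc(C=O)cc(OC)c1O | starting material
9 | 3,5-dimethoxy-4-(TIPS-oxy)benzaldehyde | COc1cc(C=O)cc(OC)c1O[Si](C(C)C)(C(C)C)C(C)C | intermediate
10 | [4-(2,2-dibromovinyl)-2,6-dimethoxyphenoxy]triisopropylsilane | COc1cc(C=C(Br)Br)cc(OC)c1O[Si](C(C)C)(C(C)C)C(C)C | intermediate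
11 | N-methoxy-N-methylcarbamoyl chloride | CON(C)C(Cl)=O | starting material
12 | lithium [3,5-dimethoxy-4-(TIPS-oxy)phenyl]acetylide | COc1cc(C#C[Li])cc(OC)c1O[Si](C(C)C)(C(C)C)C(C)C | intermediate (not isolated)
13 | 3-[3,5-dimethoxy-4-(TIPS-oxy)phenyl]-N-methoxy-N-methylprop-2-ynamide | CON(C)C(=O)C#Cc1cc(OC)c(O[Si](C(C)C)(C(C)C)C(C)C)c(OC)c1 | intermediate
14 | lithium (2R)-1-lithio-4-[3-methoxy-4-(TIPS-oxy)phenyl]butan-2-olate (same spatial arrangement as 7; the descriptor changes only because CH2Li ranks below CH2CH2Ar) | COc1cc(CC[C@H](O[Li])C[Li])ccc1O[Si](C(C)C)(C(C)C)C(C)C | intermediate (not isolated)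
15 | (5S)-1-[3,5-dimethoxy-4-(TIPS-oxy)phenyl]-5-hydroxy-7-[3-methoxy-4-(TIPS-oxy)phenyl]hept-1-yn-3-one | COc1cc(CC[C@H](O)CC(=O)C#Cc2cc(OC)c(O[Si](C(C)C)(C(C)C)C(C)C)c(OC)c2)ccc1O[Si](C(C)C)(C(C)C)C(C)C | intermediate (not isolated)
16 | (2S)-6-[3,5-dimethoxy-4-(TIPS-oxy)phenyl]-2-{2-[3-methoxy-4-(TIPS-oxy)phenyl]ethyl}-2,3-dihydro-4H-pyran-4-one | COc1cc(CC[C@H]2CC(=O)C=C(c3cc(OC)c(O[Si](C(C)C)(C(C)C)C(C)C)c(OC)c3)O2)ccc1O[Si](C(C)C)(C(C)C)C(C)C | intermediate
17 | (2S,6S)-2-[3,5-dimethoxy-4-(TIPS-oxy)phenyl]-6-{2-[3-methoxy-4-(TIPS-oxy)phenyl]ethyl}tetrahydro-4H-pyran-4-one | COc1cc(CC[C@H]2CC(=O)C[C@@H](c3cc(OC)c(O[Si](C(C)C)(C(C)C)C(C)C)c(OC)c3)O2)ccc1O[Si](C(C)C)(C(C)C)C(C)C | intermediate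
18 | (2S,4R,6S)-2-[3,5-dimethoxy-4-(TIPS-oxy)phenyl]-6-{2-[3-methoxy-4-(TIPS-oxy)phenyl]ethyl}tetrahydro-2H-pyran-4-ol | COc1cc(CC[C@H]2C[C@@H](O)C[C@@H](c3cc(OC)c(O[Si](C(C)C)(C(C)C)C(C)C)c(OC)c3)O2)ccc1O[Si](C(C)C)(C(C)C)C(C)C | intermediate
19 | (2S,4R,6S)-2-(4-hydroxy-3,5-dimethoxyphenyl)-6-[2-(4-hydroxy-3-methoxyphenyl)ethyl]tetrahydro-2H-pyran-4-ol | COc1cc(CC[C@H]2C[C@@H](O)C[C@@H](c3cc(OC)c(O)c(OC)c3)O2)ccc1O | target

**Step count**

Total steps: 11. Longest linear sequence: 8 steps (steps 1, 2, 3, 4, 8, 9, 10, 11).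

**Steps most likely to fail, with fallbacks**

1. Step 8. Possible failures: loss of the carbanion by β-elimination of Li2O before acylation, electron transfer from residual LiC10H8 to the ynamide, or incomplete ring closure. Fallback (Prins route): it sets out from chlorohydrin 7 and aldehyde 9 and returns at 18, bypassing steps 6–10. Compound 7 is closed with powdered KOH in Et2O to (2S)-2-{2-[3-methoxy-4-(TIPS-oxy)phenyl]ethyl}oxirane F1. CuI-catalysed opening with CH2=CHMgBr gives the homoallylic alcohol (3S)-1-[3-methoxy-4-(TIPS-oxy)phenyl]hex-5-en-3-ol F2. Prins cyclization of F2 with 9 (CF3CO2H, CH2Cl2, 0 °C) should pass through a chair oxocarbenium ion with both substituents equatorial and equatorial capture at C4, giving the all-cis trifluoroacetate (2S,4R,6S)-2-[3,5-dimethoxy-4-(TIPS-oxy)phenyl]-6-{2-[3-methoxy-4-(TIPS-oxy)phenyl]ethyl}tetrahydro-2H-pyran-4-yl trifluoroacetate F3. Mild hydrolysis (NaHCO3, MeOH/H2O) then gives 18.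

2. Step 9. Possible failures: hydrogenolysis of the electron-rich benzylic C2–O1 bond, over-reduction of the ketone, or insufficient facial selectivity. Fallback (C2 set by equilibration instead of hydrogenation): it sets out from aldehyde 9 and chlorohydrin 7 and returns at 17. Horner–Wadsworth–Emmons reaction of 9 with diethyl (N-methoxy-N-methylcarbamoylmethyl)phosphonate (NaH, THF) gives (E)-3-[3,5-dimethoxy-4-(TIPS-oxy)phenyl]-N-methoxy-N-methylprop-2-enamide F4. Addition of 14 (generated from 7 as in step 8) and aqueous NH4Cl work-up gives (1E,5S)-1-[3,5-dimethoxy-4-(TIPS-oxy)phenyl]-5-hydroxy-7-[3-methoxy-4-(TIPS-oxy)phenyl]hept-1-en-3-one F5. Acid-mediated 6-endo-trig oxa-Michael cyclization (Amberlyst-15, CH2Cl2, short exposure) under thermodynamic control should give the 2,6-cis ketone 17 with both substituents equatorial.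

3. Step 4. Possible failures: Wurtz-type homocoupling while the electron-rich benzylic Grignard reagent forms, or competing attack at the C–Cl bond of the epoxide. Fallback (no benzylic organometallic; stereocenter from catalyst control): it sets out from aldehyde 2 and returns at 7, bypassing steps 2–4. Wittig reaction of 2 with (3-chloro-2-oxopropylidene)triphenylphosphorane (toluene, 80 °C) gives (E)-1-chloro-4-[3-methoxy-4-(TIPS-oxy)phenyl]but-3-en-2-one F6. Corey–Bakshi–Shibata reduction with (S)-2-methyl-CBS-oxazaborolidine and BH3·SMe2, with the styryl group acting as the large substituent, should give (2S,3E)-1-chloro-4-[3-methoxy-4-(TIPS-oxy)phenyl]but-3-en-2-ol F7. Diimide reduction of the alkene (2-nitrobenzenesulfonyl hydrazide, Et3N) gives 7 without touching the C–Cl bond.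

**Further compounds**

F1 | step 8 | (2S)-2-{2-[3-methoxy-4-(TIPS-oxy)phenyl]ethyl}oxirane | COc1cc(CC[C@H]2CO2)ccc1O[Si](C(C)C)(C(C)C)C(C)C
F2 | step 8 | (3S)-1-[3-methoxy-4-(TIPS-oxy)phenyl]hex-5-en-3-ol | COc1cc(CC[C@H](O)CC=C)ccc1O[Si](C(C)C)(C(C)C)C(C)C
F3 | step 8 | (2S,4R,6S)-2-[3,5-dimethoxy-4-(TIPS-oxy)phenyl]-6-{2-[3-methoxy-4-(TIPS-oxy)phenyl]ethyl}tetrahydro-2H-pyran-4-yl trifluoroacetate | COc1cc(CC[C@H]2C[C@@H](OC(=O)C(F)(F)F)C[C@@H](c3cc(OC)c(O[Si](C(C)C)(C(C)C)C(C)C)c(OC)c3)O2)ccc1O[Si](C(C)C)(C(C)C)C(C)C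
F4 | step 9 | (E)-3-[3,5-dimethoxy-4-(TIPS-oxy)phenyl]-N-methoxy-N-methylprop-2-enamide | CON(C)C(=O)/C=C/c1cc(OC)c(O[Si](C(C)C)(C(C)C)C(C)C)c(OC)c1
F5 | step 9 | (1E,5S)-1-[3,5-dimethoxy-4-(TIPS-oxy)phenyl]-5-hydroxy-7-[3-methoxy-4-(TIPS-oxy)phenyl]hept-1-en-3-one | COc1cc(CC[C@H](O)CC(=O)/C=C/c2cc(OC)c(O[Si](C(C)C)(C(C)C)C(C)C)c(OC)c2)ccc1O[Si](C(C)C)(C(C)C)C(C)C
F6 | step 4 | (E)-1-chloro-4-[3-methoxy-4-(TIPS-oxy)phenyl]but-3-en-2-one | COc1cc(/C=C/C(=O)CCl)ccc1O[Si](C(C)C)(C(C)C)C(C)C
F7 | step 4 | (2S,3E)-1-chloro-4-[3-methoxy-4-(TIPS-oxy)phenyl]but-3-en-2-ol | COc1cc(/C=C/[C@H](O)CCl)ccc1O[Si](C(C)C)(C(C)C)C(C)C
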